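**Strategy.** Rings: A, the 3,5-dihydroxyphenoxy ring; B, the dioxin benzene ring carrying it; C and D, the inner and outer rings of the dibenzofuran. The route rests on cutting the dioxin C–O bond between the oxygen on C2 of ring C and the ring-B carbon that lies between two aryloxy-bearing carbons (the ring-A ether carbon and the second dioxin carbon). A carbonyl inserted there gives a seven-membered depsidone lactone, built by stepwise ether and ester formation, which fixes the orientation of ring B. One nickel-catalysed decarbonylation expels CO and contracts the lactone to the dioxin. The precursor is the heptamethyl depsidone, its carbonyl derived from a formyl group that activated both fluoride displacements.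

Key step: step 14

Assumption: 5-bromo-4-fluoro-2-methoxybenzaldehyde and 2,6-difluoro-3,5-dimethoxybenzoic acid are taken as purchasable catalogue compounds.
Numbering in names: dibenzo[b,d]furan, with C1 the bay carbon of ring C, C4 next to the furan oxygen, and C9 the bay carbon of ring D.
Design remark: all seven spectator oxygens are carried as methyl ethers through the key step, because benzylic C–O bonds would be at risk from zerovalent nickel. The single benzyl ether is removed before lactonisation.

**Step 1**
Reactants: 1 5-bromo-4-fluoro-2-methoxybenzaldehyde; 2 3,5-dimethoxyphenol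
Product: 3 5-bromo-4-(3,5-dimethoxyphenoxy)-2-methoxybenzaldehyde
Conditions: K2CO3, DMF, 80 °C
Reagents that add atoms: none
Why: SNAr: the fluoride is para to the formyl group and ortho to bromine, so the phenoxide of 2 should displace it cleanly, while the bromide, meta to the formyl group, stays for the next step.

**Step 2**
Reactants: 3 5-bromo-4-(3,5-dimethoxyphenoxy)-2-methoxybenzaldehyde
Product: 4 3,7,9-trimethoxydibenzo[b,d]furan-2-carbaldehyde
Conditions: Pd(OAc)2 (5 mol%), PCy3·HBF4 (10 mol%), K2CO3, DMA, 130 °C
Reagents that add atoms: none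
Why: Intramolecular palladium-catalysed direct C–H arylation (concerted metalation–deprotonation): after insertion into the C–Br bond, either of the two equivalent ortho C–H positions of the symmetric dimethoxyphenoxy ring leads to the same dibenzofuran, with methoxy groups at C7 and C9.

**Step 3**
Reactants: 4 3,7,9-trimethoxydibenzo[b,d]furan-2-carbaldehyde
Product: 6 3,7,9-trimethoxydibenzo[b,d]furan-2-ol, via formate ester 5 (not isolated)
Conditions: mCPBA, CH2Cl2, 0 °C to rt; then K2CO3 (cat.), MeOH, rt
Reagents that add atoms: mCPBA, OOC(=O)c1cccc(Cl)c1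
Why: Baeyer–Villiger (Dakin-type) oxidation: the aryl group, made electron-rich by the ortho methoxy group and the para furan oxygen, should migrate in preference to hydride, and mild methanolysis of the formate frees the C2 phenol.

**Step 4**
Reactants: 6 3,7,9-trimethoxydibenzo[b,d]furan-2-ol
Product: 8 2-hydroxy-3,7,9-trimethoxydibenzo[b,d]furan-1-carbaldehyde, via hydroxymethyl phenol 7 (not isolated)
Conditions: MgCl2, Et3N, (CH2O)n, MeCN, reflux
Reagents that add atoms: paraformaldehyde (as formaldehyde), C=O
Why: Casnati–Skattebøl ortho-formylation: the magnesium phenoxide delivers formaldehyde through a six-membered transition state to the only free ortho carbon, C1 (C3 carries the methoxy group), and a second formaldehyde oxidises the hydroxymethyl intermediate by Oppenauer-type hydride transfer.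

**Step 5**
Reactants: 8 2-hydroxy-3,7,9-trimethoxydibenzo[b,d]furan-1-carbaldehyde
Product: 9 2-(benzyloxy)-3,7,9-trimethoxydibenzo[b,d]furan-1-carbaldehyde
Conditions: BnBr, K2CO3, DMF, 50 °C
Reagents that add atoms: benzyl bromide, BrCc1ccccc1
Why: Williamson etherification of the salicylaldehyde-type phenol, which places the hydrogenolysable group on the C2 oxygen before the C1 oxygen is unveiled.

**Step 6**
Reactants: 9 2-(benzyloxy)-3,7,9-trimethoxydibenzo[b,d]furan-1-carbaldehyde
Product: 11 2-(benzyloxy)-3,7,9-trimethoxydibenzo[b,d]furan-1-ol, via formate ester 10 (not isolated)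
Conditions: mCPBA, CH2Cl2, 0 °C to rt; then K2CO3 (cat.), MeOH, rt
Reagents that add atoms: mCPBA, OOC(=O)c1cccc(Cl)c1
Why: Baeyer–Villiger oxidation of an ortho-alkoxybenzaldehyde to the aryl formate and methanolysis turn the formyl carbon into the free bay hydroxyl on C1 while the C2 oxygen stays benzylated, so the two neighbouring oxygens are told apart without any selective protection.

**Step 7**
Reactants: 12 2,6-difluoro-3,5-dimethoxybenzoic acid
Product: 13 (2,6-difluoro-3,5-dimethoxyphenyl)methanol
Conditions: BH3·THF, THF, 0 °C to rt; aqueous work-up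
Reagents that add atoms: none
Why: Borane reduction of a carboxylic acid to the primary alcohol, which leaves aryl fluorides and methyl ethers untouched.

**Step 8**
Reactants: 13 (2,6-difluoro-3,5-dimethoxyphenyl)methanol
Product: 14 2,6-difluoro-3,5-dimethoxybenzaldehyde
Conditions: Dess–Martin periodinane, CH2Cl2, rt
Reagents that add atoms: none
Why: Dess–Martin oxidation of a benzylic alcohol stops at the aldehyde, and the formyl group is a stronger and less twisted SNAr activator than an ester flanked by two ortho substituents.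

**Step 9**
Reactants: 11 2-(benzyloxy)-3,7,9-trimethoxydibenzo[b,d]furan-1-ol; 14 2,6-difluoro-3,5-dimethoxybenzaldehyde
Product: 15 2-{[2-(benzyloxy)-3,7,9-trimethoxydibenzo[b,d]furan-1-yl]oxy}-6-fluoro-3,5-dimethoxybenzaldehyde
Conditions: Cs2CO3, DMSO, 90 °C (14 in twofold excess)
Reagents that add atoms: none
Why: SNAr: the ortho formyl group stabilises the Meisenheimer adduct and the second, meta fluorine adds inductive activation, so the hindered bay phenoxide should displace one fluoride, fluoride being the least sterically demanding leaving group for this tetra-ortho-substituted ether, while the excess of 14 disfavours double substitution.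

**Step 10**
Reactants: 15 2-{[2-(benzyloxy)-3,7,9-trimethoxydibenzo[b,d]furan-1-yl]oxy}-6-fluoro-3,5-dimethoxybenzaldehyde; 2 3,5-dimethoxyphenol
Product: 16 2-{[2-(benzyloxy)-3,7,9-trimethoxydibenzo[b,d]furan-1-yl]oxy}-6-(3,5-dimethoxyphenoxy)-3,5-dimethoxybenzaldehyde
Conditions: Cs2CO3, DMSO, 110 °C (2 in excess)
Reagents that add atoms: none
Why: Second SNAr ortho to the formyl group with the small, strongly nucleophilic phenoxide of 2 in excess, which places the formyl carbon between two aryloxy groups.

**Step 11**
Reactants: 16 2-{[2-(benzyloxy)-3,7,9-trimethoxydibenzo[b,d]furan-1-yl]oxy}-6-(3,5-dimethoxyphenoxy)-3,5-dimethoxybenzaldehyde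
Product: 17 2-{[2-(benzyloxy)-3,7,9-trimethoxydibenzo[b,d]furan-1-yl]oxy}-6-(3,5-dimethoxyphenoxy)-3,5-dimethoxybenzoic acid
Conditions: NaClO2, NaH2PO4, 2-methyl-2-butene (large excess), t-BuOH/THF/H2O, 0 °C to rt
Reagents that add atoms: sodium chlorite, [Na+].[O-]Cl=O
Why: Pinnick (Lindgren) oxidation of a hindered, non-enolisable aldehyde to the acid under buffered conditions, with the excess alkene trapping hypochlorous acid before it can chlorinate the electron-rich rings.

**Step 12**
Reactants: 17 2-{[2-(benzyloxy)-3,7,9-trimethoxydibenzo[b,d]furan-1-yl]oxy}-6-(3,5-dimethoxyphenoxy)-3,5-dimethoxybenzoic acid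
Product: 18 2-(3,5-dimethoxyphenoxy)-6-[(2-hydroxy-3,7,9-trimethoxydibenzo[b,d]furan-1-yl)oxy]-3,5-dimethoxybenzoic acid
Conditions: H2 (1 atm), 10% Pd/C, EtOAc/MeOH, rt
Reagents that add atoms: none
Why: Hydrogenolysis of the benzyl aryl ether over Pd/C; methyl ethers, diaryl ethers and the carboxylic acid are inert.

**Step 13**
Reactants: 18 2-(3,5-dimethoxyphenoxy)-6-[(2-hydroxy-3,7,9-trimethoxydibenzo[b,d]furan-1-yl)oxy]-3,5-dimethoxybenzoic acid
Product: 19 heptamethyl depsidone (seven-membered lactone: ring-B carboxyl esterified by the C2 oxygen of the dibenzofuran, ring-B oxygen ortho to it bound to C1)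
Conditions: EDC·HCl, DMAP, CH2Cl2, high dilution, rt
Reagents that add atoms: none
Why: Steglich-type carbodiimide lactonisation: O-acylation of the single free phenol closes the seven-membered depsidone, and the acid-free activation avoids Friedel–Crafts closure onto ring A to a xanthone.

**Step 14**
Reactants: 19 heptamethyl depsidone
Product: 20 heptamethyl ether of the target (dibenzo-1,4-dioxin fused at C1/C2 of the dibenzofuran)
Conditions: Ni(cod)2 (30 mol%), dcypt [3,4-bis(dicyclohexylphosphino)thiophene] (60 mol%), K3PO4, m-xylene, 160 °C, argon sweep to remove CO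
Reagents that add atoms: none
Why: Proposed new method: zerovalent nickel bearing the electron-rich bisphosphine dcypt should insert into the acyl C–O bond of the lactone, the acyl nickel aryloxide should lose CO, and C–O reductive elimination from the seven-membered aryl–nickel–aryloxide metallacycle should form the bond between the ring-B carbon and the C2 oxygen of ring C. The closest known reaction type is the nickel- or palladium-catalysed decarbonylative etherification of aryl arenecarboxylates to diaryl ethers, which has not been carried out on a depsidone lactone. The six-membered dioxin is closed by this reductive elimination, a one-carbon contraction of the seven-membered ring in which the existing ether bridge at C1 holds aryl and aryloxide on the same metal centre, so that neither crossover nor reorientation of ring B is possible. No stereocentre is formed. The step needs insertion into the acyl C–O bond in preference to the many aryl–O bonds (methyl ethers, diaryl ethers, furan); the lactone carbonyl, twisted out of conjugation by its two ortho aryloxy groups and held in a strained seven-membered ring, is the only activated C–O bond, and the two ortho oxygens should also speed CO loss and reductive elimination from the crowded aryl nickel species.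

**Step 15**
Reactants: 20 heptamethyl ether of the target
Product: 21 CNP0256302.0 (heptaphenol target)
Conditions: BBr3 (excess), CH2Cl2, −78 °C to rt; then MeOH/H2O
Reagents that add atoms: none
Why: Lewis-acid cleavage of aryl methyl ethers by BBr3 (bromide attacks the O-methyl carbon of the boron-complexed ether); the diaryl ether, dioxin and furan C–O bonds offer no alkyl carbon and should survive.

**Compound list**
1 | 5-bromo-4-fluoro-2-methoxybenzaldehyde | COc1cc(F)c(Br)cc1C=O | starting material
2 | 3,5-dimethoxyphenol | COc1cc(O)cc(OC)c1 | starting material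
3 | 5-bromo-4-(3,5-dimethoxyphenoxy)-2-methoxybenzaldehyde | COc1cc(Oc2cc(OC)cc(OC)c2)c(Br)cc1C=O | intermediate
4 | 3,7,9-trimethoxydibenzo[b,d]furan-2-carbaldehyde | COc1cc2oc3cc(OC)cc(OC)c3c2cc1C=O | intermediate
5 | 3,7,9-trimethoxydibenzo[b,d]furan-2-yl formate | COc1cc2oc3cc(OC)cc(OC)c3c2cc1OC=O | intermediate
6 | 3,7,9-trimethoxydibenzo[b,d]furan-2-ol | COc1cc2oc3cc(OC)cc(OC)c3c2cc1O | intermediate
7 | 1-(hydroxymethyl)-3,7,9-trimethoxydibenzo[b,d]furan-2-ol | COc1cc2oc3cc(OC)cc(OC)c3c2c(CO)c1O | intermediate
8 | 2-hydroxy-3,7,9-trimethoxydibenzo[b,d]furan-1-carbaldehyde | COc1cc2oc3cc(OC)cc(OC)c3c2c(C=O)c1O | intermediate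
9 | 2-(benzyloxy)-3,7,9-trimethoxydibenzo[b,d]furan-1-carbaldehyde | COc1cc2oc3cc(OC)cc(OC)c3c2c(C=O)c1OCc4ccccc4 | intermediate
10 | 2-(benzyloxy)-3,7,9-trimethoxydibenzo[b,d]furan-1-yl formate | COc1cc2oc3cc(OC)cc(OC)c3c2c(OC=O)c1OCc4ccccc4 | intermediate
11 | 2-(benzyloxy)-3,7,9-trimethoxydibenzo[b,d]furan-1-ol | COc1cc2oc3cc(OC)cc(OC)c3c2c(O)c1OCc4ccccc4 | intermediate
12 | 2,6-difluoro-3,5-dimethoxybenzoic acid | COc1cc(OC)c(F)c(C(=O)O)c1F | starting material
13 | (2,6-difluoro-3,5-dimethoxyphenyl)methanol | COc1cc(OC)c(F)c(CO)c1F | intermediate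
14 | 2,6-difluoro-3,5-dimethoxybenzaldehyde | COc1cc(OC)c(F)c(C=O)c1F | intermediate
15 | 2-{[2-(benzyloxy)-3,7,9-trimethoxydibenzo[b,d]furan-1-yl]oxy}-6-fluoro-3,5-dimethoxybenzaldehyde | COc1cc(OC)c(F)c(C=O)c1Oc2c(OCc3ccccc3)c(OC)cc4oc5cc(OC)cc(OC)c5c24 | intermediate
16 | 2-{[2-(benzyloxy)-3,7,9-trimethoxydibenzo[b,d]furan-1-yl]oxy}-6-(3,5-dimethoxyphenoxy)-3,5-dimethoxybenzaldehyde | COc1cc(OC)cc(Oc2c(OC)cc(OC)c(Oc3c(OCc4ccccc4)c(OC)cc5oc6cc(OC)cc(OC)c6c35)c2C=O)c1 | intermediate
17 | 2-{[2-(benzyloxy)-3,7,9-trimethoxydibenzo[b,d]furan-1-yl]oxy}-6-(3,5-dimethoxyphenoxy)-3,5-dimethoxybenzoic acid | COc1cc(OC)cc(Oc2c(OC)cc(OC)c(Oc3c(OCc4ccccc4)c(OC)cc5oc6cc(OC)cc(OC)c6c35)c2C(=O)O)c1 | intermediate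
18 | 2-(3,5-dimethoxyphenoxy)-6-[(2-hydroxy-3,7,9-trimethoxydibenzo[b,d]furan-1-yl)oxy]-3,5-dimethoxybenzoic acid | COc1cc(OC)cc(Oc2c(OC)cc(OC)c(Oc3c(O)c(OC)cc4oc5cc(OC)cc(OC)c5c34)c2C(=O)O)c1 | intermediate
19 | heptamethyl depsidone (seven-membered lactone of 18 through the C2 oxygen of the dibenzofuran) | COc1cc(OC)cc(Oc2c(OC)cc(OC)c3c2C(=O)Oc2c(OC)cc4oc5cc(OC)cc(OC)c5c4c2O3)c1 | intermediate
20 | heptamethyl ether of the target (dioxin fused at C1/C2 of the dibenzofuran, 3,5-dimethoxyphenoxy group on ring B beside the dioxin carbon bound to the C2 oxygen) | COc1cc(OC)cc(Oc2c(OC)cc(OC)c3c2Oc2c(OC)cc4oc5cc(OC)cc(OC)c5c4c2O3)c1 | intermediate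
21 | CNP0256302.0, heptaphenol | Oc1cc(O)cc(Oc2c(O)cc(O)c3c2Oc2c(O)cc4oc5cc(O)cc(O)c5c4c2O3)c1 | target

**Totals**
Total step count: 15. Longest linear sequence: 13 steps (steps 1–6 and 9–15); the ring-B branch (steps 7–8) joins at step 9.

**Steps most likely to fail**

1. Step 14 (proposed new method). The catalyst may stall at the acyl nickel stage through CO binding, or C–O reductive elimination from the electron-rich aryl nickel aryloxide may be too slow, leading to ring opening or protodecarboxylation. The fallback closes the dioxin by known chemistry and sets out from 17. Decarboxylative ipso-iodination of this 2,6-bis(aryloxy)benzoic acid (I2, K3PO4, MeCN, 100 °C) would give 2-(benzyloxy)-1-[3-(3,5-dimethoxyphenoxy)-2-iodo-4,6-dimethoxyphenoxy]-3,7,9-trimethoxydibenzo[b,d]furan F1. Debenzylation with BCl3 and pentamethylbenzene (CH2Cl2, −78 °C), which spares the aryl iodide and the methyl ethers, would give 1-[3-(3,5-dimethoxyphenoxy)-2-iodo-4,6-dimethoxyphenoxy]-3,7,9-trimethoxydibenzo[b,d]furan-2-ol F2. Intramolecular Ullmann etherification (CuI, N,N-dimethylglycine, Cs2CO3, dioxane, 100 °C) then closes the six-membered ring and comes back to the route at 20.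

2. Step 9. Fluoride displacement by the hindered bay phenoxide may be too slow at a carbon that carries ortho and para methoxy donors, so that decomposition of the aldehyde or double substitution takes over. The fallback replaces SNAr by copper-catalysed C–O coupling and sets out from 11. Dibromination of commercial 3,5-dimethoxybenzaldehyde (Br2, AcOH) would give 2,6-dibromo-3,5-dimethoxybenzaldehyde F3. Ullmann coupling of 11 with an excess of F3 (CuI, picolinic acid, K3PO4, DMSO, 90 °C), assisted by the ortho carbonyl group, would give 2-{[2-(benzyloxy)-3,7,9-trimethoxydibenzo[b,d]furan-1-yl]oxy}-6-bromo-3,5-dimethoxybenzaldehyde F4. A second Ullmann coupling with 2 under the same conditions comes back to the route at 16.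

3. Step 4. The magnesium-templated hydroxymethylation may not reach the bay carbon C1 because of crowding by the methoxy group on C9, leaving 6 unchanged or giving polymeric condensation products. The fallback introduces the oxygen through a halogen and sets out from 6. Amine-catalysed ortho-bromination (NBS, i-Pr2NH cat., CH2Cl2, 0 °C) would give 1-bromo-3,7,9-trimethoxydibenzo[b,d]furan-2-ol F5. Benzylation (BnBr, K2CO3, DMF) would give 2-(benzyloxy)-1-bromo-3,7,9-trimethoxydibenzo[b,d]furan F6. Bromine–lithium exchange and borylation (n-BuLi, THF, −78 °C; B(OMe)3) would give dimethyl [2-(benzyloxy)-3,7,9-trimethoxydibenzo[b,d]furan-1-yl]boronate F7, which is oxidised without isolation (H2O2, NaOH) and comes back to the route at 11.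

**Further compounds**
F1 | step 14 | 2-(benzyloxy)-1-[3-(3,5-dimethoxyphenoxy)-2-iodo-4,6-dimethoxyphenoxy]-3,7,9-trimethoxydibenzo[b,d]furan | COc1cc(OC)cc(Oc2c(OC)cc(OC)c(Oc3c(OCc4ccccc4)c(OC)cc5oc6cc(OC)cc(OC)c6c35)c2I)c1
F2 | step 14 | 1-[3-(3,5-dimethoxyphenoxy)-2-iodo-4,6-dimethoxyphenoxy]-3,7,9-trimethoxydibenzo[b,d]furan-2-ol | COc1cc(OC)cc(Oc2c(OC)cc(OC)c(Oc3c(O)c(OC)cc4oc5cc(OC)cc(OC)c5c34)c2I)c1
F3 | step 9 | 2,6-dibromo-3,5-dimethoxybenzaldehyde | COc1cc(OC)c(Br)c(C=O)c1Br
F4 | step 9 | 2-{[2-(benzyloxy)-3,7,9-trimethoxydibenzo[b,d]furan-1-yl]oxy}-6-bromo-3,5-dimethoxybenzaldehyde | COc1cc(OC)c(Br)c(C=O)c1Oc2c(OCc3ccccc3)c(OC)cc4oc5cc(OC)cc(OC)c5c24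
F5 | step 4 | 1-bromo-3,7,9-trimethoxydibenzo[b,d]furan-2-ol | COc1cc2oc3cc(OC)cc(OC)c3c2c(Br)c1O
F6 | step 4 | 2-(benzyloxy)-1-bromo-3,7,9-trimethoxydibenzo[b,d]furan | COc1cc2oc3cc(OC)cc(OC)c3c2c(Br)c1OCc4ccccc4
F7 | step 4 | dimethyl [2-(benzyloxy)-3,7,9-trimethoxydibenzo[b,d]furan-1-yl]boronate | COB(OC)c1c(OCc2ccccc2)c(OC)cc3oc4cc(OC)cc(OC)c4c13
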